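**Retrosynthetic overview**

1. Both rings are closed in the last step and in the biosynthetic order. Ring A (ten-membered carbocycle) forms by C6–C7 bond formation within an acyclic (2Z,6Z)-farnesane-type 12-oate: the C7=C11 π-bond attacks the C6 carbonyl and C11=C13 is regenerated. Ring B (γ-lactone) then forms by O6→C12 acyl transfer, in the same flask, with indium and the free C8–OH as directing group.
2. The seco chain already carries every oxygen of the target. Its C7=C11(CO2Me)CH2Br end comes from a C7 aldehyde and methyl propiolate (vinylalumination, then SN2' bromination).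
3. C3–C4 is made by an asymmetric Ni/Cr coupling of a C3 aldehyde with (Z)-3-iodo-1,1-dimethoxybut-2-ene (C4–C6 and C15; Z geometry from propargyl alcohol hydroalumination).
4. C1=C10 (Z) is made by a Wittig reaction of an L-tartrate-derived α-alkoxy methyl ketone (C7–C10 and C14; C8 and C9 from the chiral pool) with a C1–C3 acetal ylide.
5. Side chains: acetate on O3; the (2R,3S)-epoxy acid (Sharpless epoxidation of tiglyl alcohol, then oxidation) is esterified on O9 before the chain is completed.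

Assumption: the target is read as the (1(10)Z,4Z)-germacra-1(10),4,11(13)-trien-12,6-olide with 3S,6S,7R,8S,9S centres and a (2R,3S)-2,3-dimethyloxirane-2-carbonyl ester on O9; atom labels C1–C15 in the Why lines are germacrane labels of the target, and (E)-2-methylbut-2-en-1-ol and the sulfonamide ligand of step 13 are taken as purchasable.

**Route**

Step 1
Reactants: 1 3-bromo-1,1-dimethoxypropane
Product: 2 (3,3-dimethoxypropyl)triphenylphosphonium bromide
Conditions: PPh3, MeCN, reflux
Reagents that add atoms: triphenylphosphine, c1ccc(cc1)P(c1ccccc1)c1ccccc1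
Why: SN2 quaternisation of the primary bromide by PPh3 (phosphonium salt formation); the acetal is inert and no stereocentre is present.

Step 2
Reactants: 3 dimethyl (4R,5R)-2,2-dimethyl-1,3-dioxolane-4,5-dicarboxylate
Product: 4 (4R,5R)-N4,N5-dimethoxy-N4,N5,2,2-tetramethyl-1,3-dioxolane-4,5-dicarboxamide
Conditions: MeNH(OMe)·HCl, i-PrMgCl, THF, −20 → 0 °C
Reagents that add atoms: N,O-dimethylhydroxylamine hydrochloride, CNOC.Cl
Why: Weinreb amide formation by aminolysis of both esters with the magnesium amide; the two R centres of L-tartaric acid sit in the trans-dioxolane, the more stable isomer, so they are not epimerised.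

Step 3
Reactants: 4 bis(N-methoxy-N-methylamide)
Product: 5 (4R,5R)-5-acetyl-N-methoxy-N,2,2-trimethyl-1,3-dioxolane-4-carboxamide
Conditions: MeMgBr (1.1 equiv), THF, −78 → −20 °C; aq. NH4Cl
Reagents that add atoms: methylmagnesium bromide, C[Mg]Br
Why: Weinreb ketone synthesis run as a mono-addition: the two amides of the C2-symmetric substrate are homotopic, one equivalent of Grignard reagent converts one of them, and the ketone is released only on work-up so it cannot add again; this brings in C14 and makes the C10 carbonyl.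

Step 4
Reactants: 2 phosphonium bromide; 5 keto amide
Product: 7 (4R,5S)-5-[(2Z)-5,5-dimethoxypent-2-en-2-yl]-N-methoxy-N,2,2-trimethyl-1,3-dioxolane-4-carboxamide, via ylide 6 (not isolated)
Conditions: 2, KN(SiMe3)2, THF, −78 °C; then 5, −78 °C → rt
Reagents that add atoms: none
Why: Wittig olefination of an α-alkoxy methyl ketone with a salt-free non-stabilised ylide, which is Z-selective (Still's route to Z-trisubstituted allylic ethers), so C2 and C9 are cis across C1=C10; C8 and C9 are not touched.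

Step 5
Reactants: 7 Z-alkenyl acetonide amide
Product: 8 (2R,3S,4Z)-2,3-dihydroxy-N,7,7-trimethoxy-N,4-dimethylhept-4-enamide
Conditions: TsOH·H2O (cat.), MeOH, 40 °C
Reagents that add atoms: none
Why: Acid-catalysed transketalisation in methanol takes off the acetonide as 2,2-dimethoxypropane while exchange of the dimethyl acetal is degenerate; no stereocentre is touched.

Step 6
Reactants: 9 (2E)-2-methylbut-2-en-1-ol
Product: 10 [(2S,3S)-2,3-dimethyloxiran-2-yl]methanol
Conditions: Ti(OiPr)4 (cat.), L-(+)-diethyl tartrate (cat.), t-BuOOH, 4 Å molecular sieves, CH2Cl2, −20 °C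
Reagents that add atoms: tert-butyl hydroperoxide, CC(C)(C)OO
Why: Sharpless asymmetric epoxidation: with L-(+)-tartrate the oxygen is delivered to the face that gives the (2S,3S)-epoxy alcohol (the same sense as (E)-hex-2-en-1-ol giving the (2S,3S)-epoxide), and the E-alkene makes the two methyl groups cis.

Step 7
Reactants: 10 epoxy alcohol
Product: 11 (2R,3S)-2,3-dimethyloxirane-2-carboxylic acid
Conditions: RuCl3 (cat.), NaIO4, MeCN/EtOAc/H2O, 0 °C → rt
Reagents that add atoms: sodium periodate, [Na+].[O-]I(=O)(=O)=O; water, O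
Why: Ruthenium-catalysed periodate oxidation of the primary alcohol to the acid (Sharpless conditions for epoxy alcohols) leaves the epoxide intact; the C2 descriptor changes from S to R only because CO2H now outranks C3.

Step 8
Reactants: 8 diol amide; 11 epoxy acid
Product: 13 (2R,3S,4Z)-2-hydroxy-7,7-dimethoxy-1-[methoxy(methyl)amino]-4-methyl-1-oxohept-4-en-3-yl (2R,3S)-2,3-dimethyloxirane-2-carboxylate, via mixed anhydride 12 (not isolated)
Conditions: 11, 2,4,6-trichlorobenzoyl chloride, Et3N, THF, 0 °C; then 8, DMAP, toluene, −20 → 0 °C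
Reagents that add atoms: none
Why: Yamaguchi esterification: the allylic C9 hydroxyl is acylated in preference to the C8 hydroxyl, which is deactivated by the neighbouring amide carbonyl (inductive effect, internal hydrogen bond), and the hindered acyl group does not migrate; no stereocentre is touched.

Step 9
Reactants: 13 C9 ester with free C8 hydroxyl
Product: 15 (2R,3S,4Z)-1-[methoxy(methyl)amino]-4-methyl-1,7-dioxo-2-[(triethylsilyl)oxy]hept-4-en-3-yl (2R,3S)-2,3-dimethyloxirane-2-carboxylate, via lutidinium salt 14 (not isolated)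
Conditions: Et3SiOTf, 2,6-lutidine, CH2Cl2, 0 °C; then H2O
Reagents that add atoms: triethylsilyl trifluoromethanesulfonate, CC[Si](CC)(CC)OS(=O)(=O)C(F)(F)F; water, O
Why: Fujioka acetal cleavage: Et3SiOTf and 2,6-lutidine turn the dimethyl acetal into a pyridinium salt that water hydrolyses to the aldehyde without acid (the β,γ-alkene stays out of conjugation), and the same reagent silylates the free C8 hydroxyl.

Step 10
Reactants: 16 but-2-yn-1-ol
Product: 18 (2Z)-3-iodobut-2-en-1-ol, via vinylalanate 17 (not isolated)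
Conditions: NaAlH2(OCH2CH2OMe)2, THF, 0 °C → rt; then iodine, −78 °C
Reagents that add atoms: iodine, [I][I]
Why: Hydroxyl-directed trans-hydroalumination of the propargylic alcohol puts aluminium on C3 cis to the CH2O group, and iodinolysis with retention gives the Z-alkenyl iodide.

Step 11
Reactants: 18 Z-iodo alcohol
Product: 19 (2Z)-3-iodobut-2-enal
Conditions: MnO2, CH2Cl2, rt
Reagents that add atoms: none
Why: Allylic alcohol oxidation with activated MnO2 stops at the aldehyde and keeps the alkene geometry.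

Step 12
Reactants: 19 Z-iodo enal
Product: 20 (2Z)-3-iodo-1,1-dimethoxybut-2-ene
Conditions: HC(OMe)3, MeOH, PPTS (cat.), 0 °C → rt
Reagents that add atoms: trimethyl orthoformate, COC(OC)OC
Why: Acid-catalysed acetalisation driven by the orthoformate; the weak acid leaves the Z geometry intact.

Step 13
Reactants: 15 C3 aldehyde; 20 Z-iodo acetal
Product: 21 (2R,3S,4Z,7S,8Z)-7-hydroxy-10,10-dimethoxy-1-[methoxy(methyl)amino]-4,8-dimethyl-1-oxo-2-[(triethylsilyl)oxy]deca-4,8-dien-3-yl (2R,3S)-2,3-dimethyloxirane-2-carboxylate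
Conditions: CrCl2, NiCl2 (cat.), Et3N, Kishi-type ligand (R)-N-[2-(4-isopropyl-4,5-dihydro-1,3-oxazol-2-yl)-6-methylphenyl]methanesulfonamide, THF, rt
Reagents that add atoms: none
Why: Asymmetric Nozaki–Hiyama–Kishi coupling: the Z-alkenyl iodide is transferred through nickel to chromium with retention of geometry and adds only to the aldehyde (amide, esters, epoxide, acetal and silyl ether are inert), and the chiral chromium sulfonamide complex directs Re-face attack, which sets C3 (C7 of the chain) as S.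

Step 14
Reactants: 21 C3 alcohol
Product: 22 (2R,3S,4Z,7S,8Z)-7-acetoxy-10,10-dimethoxy-1-[methoxy(methyl)amino]-4,8-dimethyl-1-oxo-2-[(triethylsilyl)oxy]deca-4,8-dien-3-yl (2R,3S)-2,3-dimethyloxirane-2-carboxylate
Conditions: Ac2O, pyridine, DMAP (cat.), CH2Cl2, 0 °C
Reagents that add atoms: acetic anhydride, CC(=O)OC(C)=O
Why: DMAP-catalysed acetylation of the only free hydroxyl, with retention at C3.

Step 15
Reactants: 22 acetate amide
Product: 23 (2R,3S,4Z,7S,8Z)-7-acetoxy-10,10-dimethoxy-4,8-dimethyl-1-oxo-2-[(triethylsilyl)oxy]deca-4,8-dien-3-yl (2R,3S)-2,3-dimethyloxirane-2-carboxylate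
Conditions: Cp2Zr(H)Cl, THF, rt, 20 min
Reagents that add atoms: none
Why: Reduction of the N-methoxy-N-methylamide to the aldehyde with Cp2Zr(H)Cl (Georg's amide reduction) is chemoselective over the three carboxylic esters, the epoxide and the acetal and is neutral, so the C8 centre is not epimerised.

Step 16
Reactants: 23 C7 aldehyde; 24 methyl propiolate
Product: 26 methyl (3RS,4S,5S,6Z,9S,10Z)-9-acetoxy-5-{[(2R,3S)-2,3-dimethyloxirane-2-carbonyl]oxy}-3-hydroxy-12,12-dimethoxy-6,10-dimethyl-2-methylidene-4-[(triethylsilyl)oxy]dodeca-6,10-dienoate, via vinylalane 25 (not isolated)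
Conditions: 24, i-Bu2AlH, N-methylmorpholine N-oxide, THF, 0 °C; then 23, 0 °C
Reagents that add atoms: none
Why: Vinylalumination, a non-basic equivalent of the Morita–Baylis–Hillman reaction: hydroalumination of the propiolate gives the α-aluminoacrylate, which adds to the aldehyde, so the β-acyloxy aldehyde never meets an amine base and cannot eliminate; the new carbinol centre (both epimers) disappears in step 17.

Step 17
Reactants: 26 allylic alcohol
Product: 27 methyl (2Z,4S,5S,6Z,9S,10Z)-9-acetoxy-2-(bromomethyl)-5-{[(2R,3S)-2,3-dimethyloxirane-2-carbonyl]oxy}-12,12-dimethoxy-6,10-dimethyl-4-[(triethylsilyl)oxy]dodeca-2,6,10-trienoate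
Conditions: N-bromosuccinimide, Me2S, CH2Cl2, −20 → 0 °C
Reagents that add atoms: N-bromosuccinimide, O=C1CCC(=O)N1Br
Why: Corey–Kim-type activation of the allylic alcohol and SN2' attack of bromide give the (Z)-2-(bromomethyl)enoate (C8 cis to CH2Br and trans to the ester), the usual outcome for such adducts.

Step 18
Reactants: 27 Z-allylic bromide
Product: 30 (3S,6S,7R,8S,9S,1(10)Z,4Z)-3-acetoxy-8-hydroxy-9-{[(2R,3S)-2,3-dimethyloxirane-2-carbonyl]oxy}germacra-1(10),4,11(13)-trien-12,6-olide, via hydroxy enal bromide 28 (not isolated), via seco hydroxy ester 29 (not isolated)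
Conditions: AcOH/THF/H2O (3:1:1), 0 °C → rt; then THF/H2O to 1 mM, In powder, rt
Reagents that add atoms: water, O
Why: Proposed new method: after acid removal of the silyl ether and the acetal, indium inserts into the allylic carbon–bromine bond, the free C8–OH binds the metal on one face of the C7=C11 π-bond, and C7 attacks the tethered Z-enal carbonyl through a closed six-membered transition state, which forms the C6–C7 bond that the germacrene cyclase forms (ring A) and regenerates C11=C13; the Z-bromide gives the 6,7-syn adduct and delivery syn to O8 gives 7R, hence 6S, and the C6 alkoxide, cis to the ester, then closes the 12,6-lactone (ring B) as in costunolide biosynthesis; the closest known reactions are the intermolecular indium Barbier allylation–lactonisation of 2-(bromomethyl)acrylates with aldehydes (syn-selective, hydroxyl-chelation control in water) and the chromium- or boron-mediated ten-membered closures used for simpler germacranolides.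

**Compound list**

1 | 3-bromo-1,1-dimethoxypropane | COC(OC)CCBr | starting material
2 | (3,3-dimethoxypropyl)triphenylphosphonium bromide | COC(OC)CC[P+](c1ccccc1)(c1ccccc1)c1ccccc1.[Br-] | intermediate
3 | dimethyl (4R,5R)-2,2-dimethyl-1,3-dioxolane-4,5-dicarboxylate (from L-tartaric acid) | COC(=O)[C@@H]1OC(C)(C)O[C@H]1C(=O)OC | starting material
4 | (4R,5R)-N4,N5-dimethoxy-N4,N5,2,2-tetramethyl-1,3-dioxolane-4,5-dicarboxamide | CON(C)C(=O)[C@@H]1OC(C)(C)O[C@H]1C(=O)N(C)OC | intermediate
5 | (4R,5R)-5-acetyl-N-methoxy-N,2,2-trimethyl-1,3-dioxolane-4-carboxamide | CC(=O)[C@@H]1OC(C)(C)O[C@H]1C(=O)N(C)OC | intermediate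
6 | (3,3-dimethoxypropylidene)triphenylphosphorane | COC(OC)CC=P(c1ccccc1)(c1ccccc1)c1ccccc1 | intermediate
7 | (4R,5S)-5-[(2Z)-5,5-dimethoxypent-2-en-2-yl]-N-methoxy-N,2,2-trimethyl-1,3-dioxolane-4-carboxamide | COC(OC)C/C=C(/C)[C@@H]1OC(C)(C)O[C@H]1C(=O)N(C)OC | intermediate
8 | (2R,3S,4Z)-2,3-dihydroxy-N,7,7-trimethoxy-N,4-dimethylhept-4-enamide | COC(OC)C/C=C(/C)[C@H](O)[C@@H](O)C(=O)N(C)OC | intermediate
9 | (2E)-2-methylbut-2-en-1-ol | C/C=C(\C)CO | starting material
10 | [(2S,3S)-2,3-dimethyloxiran-2-yl]methanol | OC[C@]1(C)O[C@H]1C | intermediate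
11 | (2R,3S)-2,3-dimethyloxirane-2-carboxylic acid | OC(=O)[C@]1(C)O[C@H]1C | intermediate
12 | (2R,3S)-2,3-dimethyloxirane-2-carboxylic 2,4,6-trichlorobenzoic anhydride | O=C(OC(=O)c1c(Cl)cc(Cl)cc1Cl)[C@]1(C)O[C@H]1C | intermediate
13 | (2R,3S,4Z)-2-hydroxy-7,7-dimethoxy-1-[methoxy(methyl)amino]-4-methyl-1-oxohept-4-en-3-yl (2R,3S)-2,3-dimethyloxirane-2-carboxylate | COC(OC)C/C=C(/C)[C@H](OC(=O)[C@]1(C)O[C@H]1C)[C@@H](O)C(=O)N(C)OC | intermediate
14 | N-(1-methoxyalkyl)-2,6-dimethylpyridinium triflate from 13: the former acetal carbon carries OMe and the lutidinium nitrogen (both epimers), O8 is triethylsilylated | COC(C/C=C(/C)[C@H](OC(=O)[C@]1(C)O[C@H]1C)[C@@H](O[Si](CC)(CC)CC)C(=O)N(C)OC)[n+]1c(C)cccc1C.[O-]S(=O)(=O)C(F)(F)F | intermediate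
15 | (2R,3S,4Z)-1-[methoxy(methyl)amino]-4-methyl-1,7-dioxo-2-[(triethylsilyl)oxy]hept-4-en-3-yl (2R,3S)-2,3-dimethyloxirane-2-carboxylate | O=CC/C=C(/C)[C@H](OC(=O)[C@]1(C)O[C@H]1C)[C@@H](O[Si](CC)(CC)CC)C(=O)N(C)OC | intermediate
16 | but-2-yn-1-ol | CC#CCO | starting material
17 | sodium cyclic alkenyl(alkoxy)aluminate Na[Al(OCH2CH2OMe)2(OCH2CH=CMe)] (five-membered O–Al–C ring) | CC1=CCO[Al-]1(OCCOC)OCCOC.[Na+] | intermediate
18 | (2Z)-3-iodobut-2-en-1-ol | IC(\C)=C/CO | intermediate
19 | (2Z)-3-iodobut-2-enal | IC(\C)=C/C=O | intermediate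
20 | (2Z)-3-iodo-1,1-dimethoxybut-2-ene | IC(\C)=C/C(OC)OC | intermediate
21 | (2R,3S,4Z,7S,8Z)-7-hydroxy-10,10-dimethoxy-1-[methoxy(methyl)amino]-4,8-dimethyl-1-oxo-2-[(triethylsilyl)oxy]deca-4,8-dien-3-yl (2R,3S)-2,3-dimethyloxirane-2-carboxylate | COC(OC)/C=C(/C)[C@@H](O)C/C=C(/C)[C@H](OC(=O)[C@]1(C)O[C@H]1C)[C@@H](O[Si](CC)(CC)CC)C(=O)N(C)OC | intermediate
22 | (2R,3S,4Z,7S,8Z)-7-acetoxy-10,10-dimethoxy-1-[methoxy(methyl)amino]-4,8-dimethyl-1-oxo-2-[(triethylsilyl)oxy]deca-4,8-dien-3-yl (2R,3S)-2,3-dimethyloxirane-2-carboxylate | COC(OC)/C=C(/C)[C@@H](OC(C)=O)C/C=C(/C)[C@H](OC(=O)[C@]1(C)O[C@H]1C)[C@@H](O[Si](CC)(CC)CC)C(=O)N(C)OC | intermediate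
23 | (2R,3S,4Z,7S,8Z)-7-acetoxy-10,10-dimethoxy-4,8-dimethyl-1-oxo-2-[(triethylsilyl)oxy]deca-4,8-dien-3-yl (2R,3S)-2,3-dimethyloxirane-2-carboxylate | COC(OC)/C=C(/C)[C@@H](OC(C)=O)C/C=C(/C)[C@H](OC(=O)[C@]1(C)O[C@H]1C)[C@@H](O[Si](CC)(CC)CC)C=O | intermediate
24 | methyl propiolate | C#CC(=O)OC | starting material
25 | methyl 2-(diisobutylalumanyl)prop-2-enoate, i-Bu2Al–C(=CH2)CO2Me | C=C(C(=O)OC)[Al](CC(C)C)CC(C)C | intermediate
26 | methyl (3RS,4S,5S,6Z,9S,10Z)-9-acetoxy-5-{[(2R,3S)-2,3-dimethyloxirane-2-carbonyl]oxy}-3-hydroxy-12,12-dimethoxy-6,10-dimethyl-2-methylidene-4-[(triethylsilyl)oxy]dodeca-6,10-dienoate | COC(OC)/C=C(/C)[C@@H](OC(C)=O)C/C=C(/C)[C@H](OC(=O)[C@]1(C)O[C@H]1C)[C@@H](O[Si](CC)(CC)CC)C(O)C(=C)C(=O)OC | intermediate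
27 | methyl (2Z,4S,5S,6Z,9S,10Z)-9-acetoxy-2-(bromomethyl)-5-{[(2R,3S)-2,3-dimethyloxirane-2-carbonyl]oxy}-12,12-dimethoxy-6,10-dimethyl-4-[(triethylsilyl)oxy]dodeca-2,6,10-trienoate | COC(OC)/C=C(/C)[C@@H](OC(C)=O)C/C=C(/C)[C@H](OC(=O)[C@]1(C)O[C@H]1C)[C@@H](O[Si](CC)(CC)CC)/C=C(\CBr)C(=O)OC | intermediate
28 | methyl (2Z,4S,5S,6Z,9S,10Z)-9-acetoxy-2-(bromomethyl)-5-{[(2R,3S)-2,3-dimethyloxirane-2-carbonyl]oxy}-4-hydroxy-6,10-dimethyl-12-oxododeca-2,6,10-trienoate | O=C/C=C(/C)[C@@H](OC(C)=O)C/C=C(/C)[C@H](OC(=O)[C@]1(C)O[C@H]1C)[C@@H](O)/C=C(\CBr)C(=O)OC | intermediate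
29 | methyl 2-[(1S,2S,3S,4Z,7S,8Z,10S)-7-acetoxy-3-{[(2R,3S)-2,3-dimethyloxirane-2-carbonyl]oxy}-2,10-dihydroxy-4,8-dimethylcyclodeca-4,8-dien-1-yl]prop-2-enoate | O[C@H]1/C=C(/C)[C@@H](OC(C)=O)C/C=C(/C)[C@H](OC(=O)[C@]2(C)O[C@H]2C)[C@@H](O)[C@H]1C(=C)C(=O)OC | intermediate
30 | (3S,6S,7R,8S,9S,1(10)Z,4Z)-3-acetoxy-8-hydroxy-9-{[(2R,3S)-2,3-dimethyloxirane-2-carbonyl]oxy}germacra-1(10),4,11(13)-trien-12,6-olide | C=C1C(=O)O[C@H]2/C=C(/C)[C@@H](OC(C)=O)C/C=C(/C)[C@H](OC(=O)[C@]3(C)O[C@H]3C)[C@@H](O)[C@@H]12 | target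

**Step count**

Total: 18 steps. Longest linear sequence: 12 steps (3 → 4 → 5 → 7 → 8 → 13 → 15 → 21 → 22 → 23 → 26 → 27 → 30; steps 2–5, 8, 9, 13–18).

**Three steps most likely to fail, each with a fallback**

Step 18 (one-pot unmasking and indium ring closure). The risks are the wrong face at C7 (the 7,8-trans isomer), lactonisation onto O8 instead of O6, oligomers, and attack of the freed C8–OH on the allylic bromide. The fallback sets out from 26 and comes back at 29. Compound 26 is converted with methyl chloroformate and pyridine into allylic carbonate F1, which undergoes copper-catalysed SN2' borylation (B2pin2, CuCl, Xantphos, KOt-Bu cat., THF) to the isolable allylboronate F2 (C8 cis to CH2B). AcOH/THF/H2O then removes the silyl ether and the acetal to give hydroxy enal boronate F3. This is heated at 1 mM in toluene (80 °C), so that a metal-free allylboration through a closed six-membered transition state forms the C6–C7 bond and gives O6 borate F4. Aqueous work-up gives 29, which lactonises to 30 as in step 18.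

Step 8 (regioselective acylation of the diol). The risk is competing acylation of O8 or of both hydroxyls. The fallback sets out from 8 and comes back at 15. Compound 8 is heated with Bu2SnO in toluene (water removed) to give stannylene acetal F5, which reacts with Et3SiCl at the more acidic, amide-flanked O8 to give C8 silyl ether F6. The single remaining hydroxyl is then acylated with 11 under the Yamaguchi conditions of step 8 to give ester F7, and Et3SiOTf/2,6-lutidine followed by water converts its acetal into aldehyde 15.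

Step 13 (asymmetric Ni/Cr coupling). C3 is remote from the other centres, so its configuration rests on the ligand alone; the level and sense of induction must be checked on a model, and the β,γ-unsaturated aldehyde may isomerise. The fallback sets out from 15 and 20 and comes back at 21. The two are coupled with CrCl2 and NiCl2 (cat.) in DMF without ligand, which gives 21 together with its C3 epimer, epimeric alcohol F8. The mixture is oxidised with Dess–Martin periodinane (NaHCO3, CH2Cl2) to enone F9, and reduction with (R)-2-methyl-CBS-oxazaborolidine and catecholborane (toluene, −78 °C), the alkenyl group acting as the large substituent, returns 21 as the 3S alcohol.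

**Further compounds**

F1 | step 18 | methyl carbonate of 26 at the allylic hydroxyl (both epimers) | COC(OC)/C=C(/C)[C@@H](OC(C)=O)C/C=C(/C)[C@H](OC(=O)[C@]1(C)O[C@H]1C)[C@@H](O[Si](CC)(CC)CC)C(OC(=O)OC)C(=C)C(=O)OC
F2 | step 18 | allylboronate: analogue of 27 with CH2–B(pinacolato) in place of CH2Br, C8 cis to CH2B | COC(OC)/C=C(/C)[C@@H](OC(C)=O)C/C=C(/C)[C@H](OC(=O)[C@]1(C)O[C@H]1C)[C@@H](O[Si](CC)(CC)CC)/C=C(\CB2OC(C)(C)C(C)(C)O2)C(=O)OC
F3 | step 18 | hydroxy enal boronate: analogue of 28 with CH2–B(pinacolato) in place of CH2Br | O=C/C=C(/C)[C@@H](OC(C)=O)C/C=C(/C)[C@H](OC(=O)[C@]1(C)O[C@H]1C)[C@@H](O)/C=C(\CB2OC(C)(C)C(C)(C)O2)C(=O)OC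
F4 | step 18 | O6 pinacol borate of 29 | CC1(C)OB(O[C@H]2/C=C(/C)[C@@H](OC(C)=O)C/C=C(/C)[C@H](OC(=O)[C@]3(C)O[C@H]3C)[C@@H](O)[C@H]2C(=C)C(=O)OC)OC1(C)C
F5 | step 8 | dibutylstannylene acetal of 8 (O8 and O9 bridged by SnBu2) | COC(OC)C/C=C(/C)[C@@H]1O[Sn](CCCC)(CCCC)O[C@H]1C(=O)N(C)OC
F6 | step 8 | (2R,3S,4Z)-3-hydroxy-N,7,7-trimethoxy-N,4-dimethyl-2-[(triethylsilyl)oxy]hept-4-enamide | COC(OC)C/C=C(/C)[C@H](O)[C@@H](O[Si](CC)(CC)CC)C(=O)N(C)OC
F7 | step 8 | (2R,3S,4Z)-7,7-dimethoxy-1-[methoxy(methyl)amino]-4-methyl-1-oxo-2-[(triethylsilyl)oxy]hept-4-en-3-yl (2R,3S)-2,3-dimethyloxirane-2-carboxylate | COC(OC)C/C=C(/C)[C@H](OC(=O)[C@]1(C)O[C@H]1C)[C@@H](O[Si](CC)(CC)CC)C(=O)N(C)OC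
F8 | step 13 | (7R)-epimer of 21 (C3 epimer in germacrane labels) | COC(OC)/C=C(/C)[C@H](O)C/C=C(/C)[C@H](OC(=O)[C@]1(C)O[C@H]1C)[C@@H](O[Si](CC)(CC)CC)C(=O)N(C)OC
F9 | step 13 | 7-oxo analogue of 21 (C3 enone) | COC(OC)/C=C(/C)C(=O)C/C=C(/C)[C@H](OC(=O)[C@]1(C)O[C@H]1C)[C@@H](O[Si](CC)(CC)CC)C(=O)N(C)OC
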